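**Plan**

1. Cuts: after removal of seven silyl ethers, the target is cut at the C7–aryl bond of the central threo arylglycerol (unit B). This gives an aldehyde half (syringaresinol core with the finished erythro unit A on one phenolic oxygen and an O–CH(CH2OSi)–CHO arm on the other) and an aryl bromide half (middle guaiacyl ring already etherified with erythro unit C).
2. Units A and C are each cut at C7–aryl (Weinreb amide plus aryl Grignard) and at C8–O (Mitsunobu of a phenol with a silylated methyl glycerate); the furofuran core is (+)-syringaresinol.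
3. Forward: both core phenols are etherified at once with the (R)-glycerate, the bis-Weinreb amide is mono-arylated, the ketone is reduced and silylated, and the second amide is reduced to the aldehyde. The bromide half is built by the same sequence from 4-bromo-2-methoxyphenol and the (S)-glycerate; the halves are then joined and desilylated.
4. Stereochemistry: furofuran centres from the natural lignan; all three C8 centres from the glycerates by SN2 inversion; the two erythro C7 centres by hydride delivery inside a metal chelate of the α-aryloxy ketones; the threo C7 centre by aryl delivery inside the same kind of chelate of the α-aryloxy aldehyde.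
5. Enabling feature: the ether oxygen on C8 of unit B (the phenolic oxygen of the second 3,5-dimethoxyphenyl ring of the core, flanked by an ortho-methoxy oxygen) sits next to the aldehyde carbon and clamps magnesium to the carbonyl oxygen in a five-membered chelate. The ring carbon para to the ether oxygen of the middle guaiacyl ring is addressed as a bromide and turned into the nucleophile.

Key step: step 18

Assumption: (+)-syringaresinol, (7S,8R,7'S,8'R), is bought as the enantiopure natural lignan; lignan numbering (C7 benzylic, C8 ether-bearing, C9 primary) is used for each arylglycerol unit.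

**Step 1**
Reactants: 1 methyl (R)-2,2-dimethyl-1,3-dioxolane-4-carboxylate
Product: 2 methyl (R)-2,3-dihydroxypropanoate
Conditions: 80% aq. AcOH, 40 °C; AcOH removed with toluene
Reagents that add atoms: none
Why: Acid-catalysed acetal hydrolysis should free the diol without touching the methyl ester or the C2 stereocentre, which takes no part.

**Step 2**
Reactants: 2 methyl (R)-2,3-dihydroxypropanoate
Product: 3 methyl (R)-3-(tert-butyldiphenylsilyloxy)-2-hydroxypropanoate
Conditions: TBDPSCl (1.05 equiv), imidazole, CH2Cl2, 0 °C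
Reagents that add atoms: tert-butyl(chloro)diphenylsilane (TBDPSCl), CC(C)(C)[Si](Cl)(c1ccccc1)c1ccccc1
Why: Silyl ether formation with the bulky chlorosilane should go selectively at the primary hydroxyl and leave the secondary C2–OH free for the Mitsunobu reaction.

**Step 3**
Reactants: 4 methyl (S)-2,2-dimethyl-1,3-dioxolane-4-carboxylate
Product: 5 methyl (S)-2,3-dihydroxypropanoate
Conditions: 80% aq. AcOH, 40 °C; AcOH removed with toluene
Reagents that add atoms: none
Why: The same acid-catalysed acetal hydrolysis as in step 1 should give the enantiomeric diol with the stereocentre untouched.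

**Step 4**
Reactants: 5 methyl (S)-2,3-dihydroxypropanoate
Product: 6 methyl (S)-3-(tert-butyldiphenylsilyloxy)-2-hydroxypropanoate
Conditions: TBDPSCl (1.05 equiv), imidazole, CH2Cl2, 0 °C
Reagents that add atoms: tert-butyl(chloro)diphenylsilane (TBDPSCl), CC(C)(C)[Si](Cl)(c1ccccc1)c1ccccc1
Why: Primary-selective silyl ether formation as in step 2 should give the enantiomeric Mitsunobu partner.

**Step 5**
Reactants: 7 4-bromo-2-methoxyphenol
Product: 8 (4-bromo-2-methoxyphenoxy)(tert-butyl)dimethylsilane
Conditions: TBSCl, imidazole, DMF, rt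
Reagents that add atoms: tert-butyl(chloro)dimethylsilane (TBSCl), CC(C)(C)[Si](C)(C)Cl
Why: Phenol silylation (silyl ether formation) masks the acidic OH so that the aryl bromide can be converted into a Grignard reagent.

**Step 6**
Reactants: 8 (4-bromo-2-methoxyphenoxy)(tert-butyl)dimethylsilane
Product: 9 [4-(tert-butyldimethylsilyloxy)-3-methoxyphenyl]magnesium bromide (titrated THF solution)
Conditions: Mg turnings, I2 (cat.), THF, 40 °C → rt
Reagents that add atoms: magnesium, [Mg]
Why: Grignard reagent formation by magnesium insertion into the aryl C–Br bond should proceed normally because the aryl silyl ether is inert to arylmagnesium species; the solution serves steps 9 and 15.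

**Step 7**
Reactants: 10 (+)-syringaresinol (7S,8R,7'S,8'R); 3 methyl (R)-3-(tert-butyldiphenylsilyloxy)-2-hydroxypropanoate (3 equiv)
Product: 11 C2-symmetric bis-ester: each phenolic oxygen of the core carries an (S)-CH(CO2Me)CH2OTBDPS group
Conditions: PPh3, DIAD, THF (concentrated), 0 °C → rt
Reagents that add atoms: none
Why: Double Mitsunobu etherification, in which each phenol displaces the activated secondary hydroxyl of 3 by SN2 with inversion, should make both new C8 centres S and keep the C2 symmetry of the core.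

**Step 8**
Reactants: 11 C2-symmetric bis-ester
Product: 12 C2-symmetric bis-Weinreb amide: each phenolic oxygen carries an (S)-CH[C(O)N(OMe)Me]CH2OTBDPS group
Conditions: MeNH(OMe)·HCl, iPrMgCl, THF, −20 → −5 °C
Reagents that add atoms: N,O-dimethylhydroxylamine hydrochloride, CNOC.Cl
Why: Ester aminolysis by the chloromagnesium amide of N,O-dimethylhydroxylamine (Weinreb amide formation) at low temperature should convert both esters without epimerising the α-aryloxy centres.

**Step 9**
Reactants: 12 C2-symmetric bis-Weinreb amide; 9 [4-(tert-butyldimethylsilyloxy)-3-methoxyphenyl]magnesium bromide (0.8 equiv)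
Product: 13 mono-ketone: one arm is (S)-CH(CH2OTBDPS)–C(O)–[4-(TBSO)-3-methoxyphenyl], the other arm is the unchanged Weinreb amide
Conditions: slow addition of 9, THF, −20 → 0 °C; aq. NaH2PO4/Na2HPO4 (pH 7)
Reagents that add atoms: none
Why: Weinreb ketone synthesis, in which the aryl Grignard adds once to give a stable magnesium chelate that collapses to the ketone only on work-up, should with a deficit of 9 give the mono-ketone as the main product of a statistical mixture from which unreacted 12 is recovered and recycled.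

**Step 10**
Reactants: 13 mono-ketone
Product: 14 erythro alcohol of unit A (7R,8S) with the Weinreb amide arm unchanged
Conditions: Zn(BH4)2, Et2O, −40 → 0 °C
Reagents that add atoms: none
Why: Chelation-controlled (Cram-chelate) ketone reduction, in which zinc bridges the ketone oxygen and the C8 aryloxy oxygen and hydride enters anti to the CH2OTBDPS group, should give the 7R (erythro) alcohol while the Weinreb amide is not reduced.

**Step 11**
Reactants: 14 erythro alcohol of unit A
Product: 15 C7-O-TBS ether of unit A with the Weinreb amide arm unchanged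
Conditions: TBSOTf, 2,6-lutidine, CH2Cl2, −78 → 0 °C
Reagents that add atoms: tert-butyldimethylsilyl trifluoromethanesulfonate (TBSOTf), CC(C)(C)[Si](C)(C)OS(=O)(=O)C(F)(F)F
Why: Silyl ether formation with the reactive silyl triflate should protect the hindered secondary benzylic alcohol without affecting any other group.

**Step 12**
Reactants: 15 C7-O-TBS ether of unit A with Weinreb amide arm
Product: 16 aldehyde: the second phenolic oxygen of the core carries an (S)-CH(CHO)CH2OTBDPS arm
Conditions: i-Bu2AlH, THF, −78 °C; aq. potassium sodium tartrate; used crude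
Reagents that add atoms: none
Why: Partial reduction of the Weinreb amide by i-Bu2AlH stops at the aluminium-chelated hemiaminal, which gives the aldehyde on work-up, and low temperature with direct use should keep the α-aryloxy C8 centre intact.

**Step 13**
Reactants: 7 4-bromo-2-methoxyphenol; 6 methyl (S)-3-(tert-butyldiphenylsilyloxy)-2-hydroxypropanoate
Product: 17 methyl (R)-2-(4-bromo-2-methoxyphenoxy)-3-(tert-butyldiphenylsilyloxy)propanoate
Conditions: PPh3, DIAD, THF, 0 °C → rt
Reagents that add atoms: none
Why: Mitsunobu etherification of the phenol with the α-hydroxy ester proceeds by SN2 with inversion and should set the C8 centre of unit C as R.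

**Step 14**
Reactants: 17 methyl (R)-2-(4-bromo-2-methoxyphenoxy)-3-(tert-butyldiphenylsilyloxy)propanoate
Product: 18 (R)-2-(4-bromo-2-methoxyphenoxy)-3-(tert-butyldiphenylsilyloxy)-N-methoxy-N-methylpropanamide
Conditions: MeNH(OMe)·HCl, iPrMgCl, THF, −20 → −5 °C
Reagents that add atoms: N,O-dimethylhydroxylamine hydrochloride, CNOC.Cl
Why: Weinreb amide formation by ester aminolysis should proceed without epimerisation, and the electron-rich aryl bromide does not exchange with iPrMgCl at this temperature.

**Step 15**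
Reactants: 18 Weinreb amide of the bromide half; 9 [4-(tert-butyldimethylsilyloxy)-3-methoxyphenyl]magnesium bromide (1.3 equiv)
Product: 19 (R)-2-(4-bromo-2-methoxyphenoxy)-1-[4-(tert-butyldimethylsilyloxy)-3-methoxyphenyl]-3-(tert-butyldiphenylsilyloxy)propan-1-one
Conditions: THF, −10 → 0 °C; aq. NaH2PO4/Na2HPO4 (pH 7)
Reagents that add atoms: none
Why: Weinreb ketone synthesis should stop at the ketone after work-up, and the aryl bromide of 18 is inert to the arylmagnesium reagent.

**Step 16**
Reactants: 19 α-aryloxy aryl ketone of the bromide half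
Product: 20 (1S,2R)-2-(4-bromo-2-methoxyphenoxy)-1-[4-(tert-butyldimethylsilyloxy)-3-methoxyphenyl]-3-(tert-butyldiphenylsilyloxy)propan-1-ol (erythro)
Conditions: Zn(BH4)2, Et2O, −40 → 0 °C
Reagents that add atoms: none
Why: Chelation-controlled (Cram-chelate) ketone reduction through the zinc chelate of the ketone oxygen and the 2-methoxyphenoxy oxygen should deliver hydride anti to the CH2OTBDPS group and give the 7S (erythro) alcohol.

**Step 17**
Reactants: 20 erythro alcohol of the bromide half
Product: 21 aryl bromide half: the C7-O-TBS ether of 20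
Conditions: TBSOTf, 2,6-lutidine, CH2Cl2, −78 → 0 °C
Reagents that add atoms: tert-butyldimethylsilyl trifluoromethanesulfonate (TBSOTf), CC(C)(C)[Si](C)(C)OS(=O)(=O)C(F)(F)F
Why: Silyl ether formation with the silyl triflate should protect the secondary benzylic alcohol so that the bromide can be metalated.

**Step 18**
Reactants: 21 aryl bromide half (1.5 equiv); 16 aldehyde
Product: 24 hepta-silylated threo carbinol (unit B 7S,8S; free C7–OH), via aryllithium 22 (not isolated), via arylmagnesium bromide 23 (not isolated)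
Conditions: 21, t-BuLi (2 equiv per 21), Et2O, −78 °C; MgBr2·OEt2, −78 → −20 °C; added to 16 premixed with MgBr2·OEt2 (2 equiv) in CH2Cl2, −78 °C; aq. NaH2PO4/Na2HPO4 (pH 7)
Reagents that add atoms: none
Why: Bromine–lithium exchange at the carbon para to the ether oxygen of the middle guaiacyl ring and transmetalation give arylmagnesium 23, which adds to the aldehyde carbon of 16 while magnesium is held in a five-membered chelate by the aldehyde oxygen and the C8 ether oxygen (the phenolic oxygen of the second dimethoxyphenyl ring, backed by its ortho-methoxy oxygen). The closest known reaction type is the Cram-chelate-controlled Grignard addition to α-alkoxy aldehydes. No ring is closed; the only ring involved is the transient magnesium chelate. The new C7 centre is controlled by the existing C8 centre: in the chelate the CH2OTBDPS group shields one face, aryl is delivered to the face carrying the C8 hydrogen, and the 7S,8S (threo) alcohol should result, the same chelate giving erythro alcohols in steps 10 and 16 where hydride instead of aryl is the incoming group. The step needs chelation to outrun the open Felkin–Anh pathway, which is secured by the bulky non-coordinating silyl ether on O9, the THF-free CH2Cl2/Et2O medium, excess MgBr2 and the bidentate dimethoxyphenoxy pocket, and it needs chemoselectivity for the aldehyde, which is secured because every other oxygen function is a silyl or aryl ether. Addition at −78 °C should also outpace enolisation of the α-aryloxy aldehyde, so C8 is not scrambled.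

**Step 19**
Reactants: 24 hepta-silylated threo carbinol
Product: 25 CNP0316493.3 (target)
Conditions: Bu4NF, AcOH (1:1), THF, 0 °C → rt
Reagents that add atoms: none
Why: Fluoride-induced desilylation buffered with acetic acid should cleave all four TBS and three TBDPS ethers without base-induced damage to the p-hydroxybenzyl alcohol units or epimerisation of the furofuran.

**Compound list**

1 | methyl (R)-2,2-dimethyl-1,3-dioxolane-4-carboxylate | COC(=O)[C@H]1COC(C)(C)O1 | starting material
2 | methyl (R)-2,3-dihydroxypropanoate | COC(=O)[C@H](O)CO | intermediate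
3 | methyl (R)-3-(tert-butyldiphenylsilyloxy)-2-hydroxypropanoate | COC(=O)[C@H](O)CO[Si](c1ccccc1)(c1ccccc1)C(C)(C)C | intermediate
4 | methyl (S)-2,2-dimethyl-1,3-dioxolane-4-carboxylate | COC(=O)[C@@H]1COC(C)(C)O1 | starting material
5 | methyl (S)-2,3-dihydroxypropanoate | COC(=O)[C@@H](O)CO | intermediate
6 | methyl (S)-3-(tert-butyldiphenylsilyloxy)-2-hydroxypropanoate | COC(=O)[C@@H](O)CO[Si](c1ccccc1)(c1ccccc1)C(C)(C)C | intermediate
7 | 4-bromo-2-methoxyphenol | COc1cc(Br)ccc1O | starting material
8 | (4-bromo-2-methoxyphenoxy)(tert-butyl)dimethylsilane | COc1cc(Br)ccc1O[Si](C)(C)C(C)(C)C | intermediate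
9 | [4-(tert-butyldimethylsilyloxy)-3-methoxyphenyl]magnesium bromide | COc1cc([Mg]Br)ccc1O[Si](C)(C)C(C)(C)C | intermediate
10 | (+)-syringaresinol (7S,8R,7'S,8'R) | COc1cc(cc(OC)c1O)[C@H]1OC[C@H]2[C@@H]1CO[C@@H]2c1cc(OC)c(O)c(OC)c1 | starting material
11 | C2-symmetric bis-ester, both phenolic O bearing (S)-CH(CO2Me)CH2OTBDPS | COC(=O)[C@H](CO[Si](c1ccccc1)(c1ccccc1)C(C)(C)C)Oc1c(OC)cc(cc1OC)[C@H]1OC[C@H]2[C@@H]1CO[C@@H]2c1cc(OC)c(O[C@@H](CO[Si](c2ccccc2)(c2ccccc2)C(C)(C)C)C(=O)OC)c(OC)c1 | intermediate
12 | C2-symmetric bis-Weinreb amide, both phenolic O bearing (S)-CH[C(O)N(OMe)Me]CH2OTBDPS | CON(C)C(=O)[C@H](CO[Si](c1ccccc1)(c1ccccc1)C(C)(C)C)Oc1c(OC)cc(cc1OC)[C@H]1OC[C@H]2[C@@H]1CO[C@@H]2c1cc(OC)c(O[C@@H](CO[Si](c2ccccc2)(c2ccccc2)C(C)(C)C)C(=O)N(C)OC)c(OC)c1 | intermediate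
13 | mono-ketone (unit A C7 ketone, 8S; other arm Weinreb amide) | COc1cc(ccc1O[Si](C)(C)C(C)(C)C)C(=O)[C@H](CO[Si](c1ccccc1)(c1ccccc1)C(C)(C)C)Oc1c(OC)cc(cc1OC)[C@H]1OC[C@H]2[C@@H]1CO[C@@H]2c1cc(OC)c(O[C@@H](CO[Si](c2ccccc2)(c2ccccc2)C(C)(C)C)C(=O)N(C)OC)c(OC)c1 | intermediate
14 | erythro alcohol of unit A (7R,8S; other arm Weinreb amide) | COc1cc(ccc1O[Si](C)(C)C(C)(C)C)[C@@H](O)[C@H](CO[Si](c1ccccc1)(c1ccccc1)C(C)(C)C)Oc1c(OC)cc(cc1OC)[C@H]1OC[C@H]2[C@@H]1CO[C@@H]2c1cc(OC)c(O[C@@H](CO[Si](c2ccccc2)(c2ccccc2)C(C)(C)C)C(=O)N(C)OC)c(OC)c1 | intermediate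
15 | C7-O-TBS ether of 14 | COc1cc(ccc1O[Si](C)(C)C(C)(C)C)[C@@H](O[Si](C)(C)C(C)(C)C)[C@H](CO[Si](c1ccccc1)(c1ccccc1)C(C)(C)C)Oc1c(OC)cc(cc1OC)[C@H]1OC[C@H]2[C@@H]1CO[C@@H]2c1cc(OC)c(O[C@@H](CO[Si](c2ccccc2)(c2ccccc2)C(C)(C)C)C(=O)N(C)OC)c(OC)c1 | intermediate
16 | aldehyde half (unit A complete and silylated; other arm (S)-O–CH(CHO)CH2OTBDPS) | COc1cc(ccc1O[Si](C)(C)C(C)(C)C)[C@@H](O[Si](C)(C)C(C)(C)C)[C@H](CO[Si](c1ccccc1)(c1ccccc1)C(C)(C)C)Oc1c(OC)cc(cc1OC)[C@H]1OC[C@H]2[C@@H]1CO[C@@H]2c1cc(OC)c(O[C@@H](CO[Si](c2ccccc2)(c2ccccc2)C(C)(C)C)C=O)c(OC)c1 | intermediate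
17 | methyl (R)-2-(4-bromo-2-methoxyphenoxy)-3-(tert-butyldiphenylsilyloxy)propanoate | COc1cc(Br)ccc1O[C@H](CO[Si](c1ccccc1)(c1ccccc1)C(C)(C)C)C(=O)OC | intermediate
18 | (R)-2-(4-bromo-2-methoxyphenoxy)-3-(tert-butyldiphenylsilyloxy)-N-methoxy-N-methylpropanamide | COc1cc(Br)ccc1O[C@H](CO[Si](c1ccccc1)(c1ccccc1)C(C)(C)C)C(=O)N(C)OC | intermediate
19 | (R)-2-(4-bromo-2-methoxyphenoxy)-1-[4-(tert-butyldimethylsilyloxy)-3-methoxyphenyl]-3-(tert-butyldiphenylsilyloxy)propan-1-one | COc1cc(Br)ccc1O[C@H](CO[Si](c1ccccc1)(c1ccccc1)C(C)(C)C)C(=O)c1ccc(O[Si](C)(C)C(C)(C)C)c(OC)c1 | intermediate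
20 | (1S,2R)-2-(4-bromo-2-methoxyphenoxy)-1-[4-(tert-butyldimethylsilyloxy)-3-methoxyphenyl]-3-(tert-butyldiphenylsilyloxy)propan-1-ol | COc1cc(Br)ccc1O[C@H](CO[Si](c1ccccc1)(c1ccccc1)C(C)(C)C)[C@@H](O)c1ccc(O[Si](C)(C)C(C)(C)C)c(OC)c1 | intermediate
21 | aryl bromide half (C7-O-TBS ether of 20) | COc1cc(Br)ccc1O[C@H](CO[Si](c1ccccc1)(c1ccccc1)C(C)(C)C)[C@@H](O[Si](C)(C)C(C)(C)C)c1ccc(O[Si](C)(C)C(C)(C)C)c(OC)c1 | intermediate
22 | aryllithium from 21 (Li in place of Br) | COc1cc([Li])ccc1O[C@H](CO[Si](c1ccccc1)(c1ccccc1)C(C)(C)C)[C@@H](O[Si](C)(C)C(C)(C)C)c1ccc(O[Si](C)(C)C(C)(C)C)c(OC)c1 | intermediate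
23 | arylmagnesium bromide from 22 (MgBr in place of Li) | COc1cc([Mg]Br)ccc1O[C@H](CO[Si](c1ccccc1)(c1ccccc1)C(C)(C)C)[C@@H](O[Si](C)(C)C(C)(C)C)c1ccc(O[Si](C)(C)C(C)(C)C)c(OC)c1 | intermediate
24 | hepta-silylated target with free C7–OH in unit B (7S,8S) | COc1cc(ccc1O[Si](C)(C)C(C)(C)C)[C@@H](O[Si](C)(C)C(C)(C)C)[C@H](CO[Si](c1ccccc1)(c1ccccc1)C(C)(C)C)Oc1c(OC)cc(cc1OC)[C@H]1OC[C@H]2[C@@H]1CO[C@@H]2c1cc(OC)c(O[C@@H](CO[Si](c2ccccc2)(c2ccccc2)C(C)(C)C)[C@@H](O)c2ccc(O[C@H](CO[Si](c3ccccc3)(c3ccccc3)C(C)(C)C)[C@@H](O[Si](C)(C)C(C)(C)C)c3ccc(O[Si](C)(C)C(C)(C)C)c(OC)c3)c(OC)c2)c(OC)c1 | intermediate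
25 | CNP0316493.3 | COc1cc([C@@H](O)[C@H](CO)Oc2c(OC)cc([C@H]3OC[C@H]4[C@@H]3CO[C@@H]4c3cc(OC)c(O[C@@H](CO)[C@@H](O)c4ccc(O[C@H](CO)[C@@H](O)c5ccc(O)c(OC)c5)c(OC)c4)c(OC)c3)cc2OC)ccc1O | target

**Step count and risks**

Total step count: 19. Longest linear sequence: 10 steps (1, 2, 7, 8, 9, 10, 11, 12, 18, 19).

Steps most likely to fail:

- **Step 18.** The open Felkin–Anh addition may compete with the chelate, or the aldehyde may enolise, which would erode the threo selectivity or scramble C8. Fallback: setting out from Weinreb amide 15 (so the aldehyde is never made) and bromide 21, arylmagnesium bromide 23 is generated as in step 18 and added to 15 in THF at 0 °C. This Weinreb ketone synthesis forms the same C–C bond without a stereochemical question and gives the unit B aryl ketone F1. Reduction of F1 under non-chelating Felkin–Anh control with KBH(s-Bu)3 in THF at −78 °C (potassium counter-ion, coordinating solvent, bulky hydride entering anti to the aryloxy group) should give the threo alcohol, and the route is rejoined at 24.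

- **Step 7.** Displacement at the oxyphosphonium-activated secondary centre by the doubly ortho-substituted phenol may be slow, so that elimination of the activated glycerate takes over. Fallback: from 3, Tf2O and 2,6-lutidine in CH2Cl2 at −78 °C give methyl (R)-3-(tert-butyldiphenylsilyloxy)-2-(trifluoromethylsulfonyloxy)propanoate F2. The caesium bis-phenoxide of 10 (Cs2CO3, MeCN, −20 → 0 °C) displaces the triflate by SN2 with the same inversion, and the route is rejoined at 11.

- **Step 10.** Hydride may be delivered through the open transition state instead of the zinc chelate, which would lower the erythro selectivity on the valuable core. Fallback: the order of bond formation at C7 is reversed. From 12, one equivalent of i-Bu2AlH (THF, −78 °C) gives the mono-aldehyde mono-Weinreb amide F3 (statistical, 12 recovered). The aryltitanium triisopropoxide F4, made from 9 and ClTi(OiPr)3, adds to F3 under non-chelating Felkin–Anh control (aryl anti to the C8 aryloxy group) to give the erythro alcohol directly, rejoining the route at 14 and bypassing 13.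

**Further compounds**

F1 | step 18 | unit B aryl ketone (hepta-silylated, C7 ketone in unit B) | COc1cc(ccc1O[Si](C)(C)C(C)(C)C)[C@@H](O[Si](C)(C)C(C)(C)C)[C@H](CO[Si](c1ccccc1)(c1ccccc1)C(C)(C)C)Oc1c(OC)cc(cc1OC)[C@H]1OC[C@H]2[C@@H]1CO[C@@H]2c1cc(OC)c(O[C@@H](CO[Si](c2ccccc2)(c2ccccc2)C(C)(C)C)C(=O)c2ccc(O[C@H](CO[Si](c3ccccc3)(c3ccccc3)C(C)(C)C)[C@@H](O[Si](C)(C)C(C)(C)C)c3ccc(O[Si](C)(C)C(C)(C)C)c(OC)c3)c(OC)c2)c(OC)c1
F2 | step 7 | methyl (R)-3-(tert-butyldiphenylsilyloxy)-2-(trifluoromethylsulfonyloxy)propanoate | COC(=O)[C@H](OS(=O)(=O)C(F)(F)F)CO[Si](c1ccccc1)(c1ccccc1)C(C)(C)C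
F3 | step 10 | mono-aldehyde mono-Weinreb amide of the core (both arms 8S) | O=C[C@H](CO[Si](c1ccccc1)(c1ccccc1)C(C)(C)C)Oc1c(OC)cc(cc1OC)[C@H]1OC[C@H]2[C@@H]1CO[C@@H]2c1cc(OC)c(O[C@@H](CO[Si](c2ccccc2)(c2ccccc2)C(C)(C)C)C(=O)N(C)OC)c(OC)c1
F4 | step 10 | [4-(tert-butyldimethylsilyloxy)-3-methoxyphenyl]titanium triisopropoxide | COc1cc(ccc1O[Si](C)(C)C(C)(C)C)[Ti](OC(C)C)(OC(C)C)OC(C)C
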